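**Plan**

Rings are lettered A (benzo), B (4-hydroxyphenyl) and C (pyran) in the upper flavan, and D (benzo), E (pyrogallol) and F (pyran) in the epigallocatechin unit. Ring C (O1, C2, C3, C4, C4a, C8a) is a 2,4-cis-diaryl chroman with a bare CH2 at C3, the pattern that a ring A ortho-quinone methide (C8a=O, C4a=C4) and a styrene give in a [4+2] cycloaddition.
Retrosynthesis: the eight hydroxyls are benzylated, ring C is cut at O1–C2 and C3–C4 into 4-benzyloxystyrene and a diaryl carbinol, and the carbinol is cut at the C4–C8 (ring D) bond into an 8-lithio-epigallocatechin and a protected 2,4-dihydroxybenzaldehyde.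
Forward: (-)-epigallocatechin (rings D, E, F) is benzylated and brominated at C8; bromine–lithium exchange and addition to 2-allyloxy-4-benzyloxybenzaldehyde attach ring A; deallylation frees the ortho phenol; the acid-catalysed cycloaddition with the styrene (ring B) closes ring C, the only ring built; hydrogenolysis ends the route.
Stereochemistry: C2 and C3 of ring F are those of natural (2R,3R)-epigallocatechin and are never touched. C4 (S) is set by a chiral N-triflylphosphoramide that controls the face of the methide carbon. C2 (S) follows from C4 through the endo transition state of the (E)-quinone methide, which places rings B and D cis.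

Key step: step 8

Assumption: the N-triflylphosphoramide is taken as the antipode that furnishes the (2S,4S) upper unit, with a test run to show the sense of induction.

**Route**

Step 1
Reactants: 1 (-)-epigallocatechin
Product: 2 5,7,3',4',5'-penta-O-benzylepigallocatechin (3-OH free)
Conditions: BnBr (5.5 equiv), K2CO3, DMF, argon, 0 °C to rt
Reagents that add atoms: benzyl bromide, BrCc1ccccc1
Why: Williamson etherification in which carbonate ionises the five phenols but not the secondary 3-OH, while the inert atmosphere protects the pyrogallol ring and the mild temperature keeps C2 from epimerising, so both stereocentres should pass through unchanged.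

Step 2
Reactants: 2 5,7,3',4',5'-penta-O-benzylepigallocatechin
Product: 3 8-bromo-5,7,3',4',5'-penta-O-benzylepigallocatechin
Conditions: NBS (1.0 equiv), CH2Cl2, -40 °C to 0 °C
Reagents that add atoms: N-bromosuccinimide, O=C1CCC(=O)N1Br
Why: Electrophilic aromatic bromination should take place on ring D, which has three ortho/para oxygen donors, and there at C8 rather than at C6 (flanked by two benzyloxy groups), as is known for benzyl-protected flavan-3-ols, one equivalent at low temperature sparing ring E.

Step 3
Reactants: 3 8-bromo-5,7,3',4',5'-penta-O-benzylepigallocatechin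
Product: 4 8-bromo-3,5,7,3',4',5'-hexa-O-benzylepigallocatechin
Conditions: NaH, BnBr, Bu4NI (cat.), THF, 0 °C to rt
Reagents that add atoms: benzyl bromide, BrCc1ccccc1
Why: Williamson etherification of the secondary alkoxide removes the only acidic proton before the lithiation, the aryl bromide and the stereocentres being inert to NaH.

Step 4
Reactants: 5 4-benzyloxy-2-hydroxybenzaldehyde
Product: 6 2-allyloxy-4-benzyloxybenzaldehyde
Conditions: allyl bromide, K2CO3, DMF, rt
Reagents that add atoms: allyl bromide, C=CCBr
Why: Williamson etherification installs an allyl mask that tolerates an aryllithium and later leaves under neutral catalysis by zerovalent palladium without touching benzyl ethers or an acid-labile carbinol.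

Step 5
Reactants: 4 8-bromo-3,5,7,3',4',5'-hexa-O-benzylepigallocatechin; 6 2-allyloxy-4-benzyloxybenzaldehyde
Product: 8 hexa-O-benzyl-8-[(2-allyloxy-4-benzyloxyphenyl)hydroxymethyl]epigallocatechin as a mixture of both carbinol epimers, via aryllithium 7 (not isolated)
Conditions: t-BuLi (2.1 equiv), THF, -78 °C; then 6, -78 °C to -30 °C; H2O
Reagents that add atoms: none
Why: Bromine–lithium exchange outruns deprotonation of the benzyl ethers at -78 °C, and the C8 aryllithium, of a type known to add to carbonyl groups in benzylated flavan-3-ols, undergoes 1,2-addition to the non-enolisable aldehyde; the new carbinol centre forms unselectively, which is of no consequence because step 8 erases it.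

Step 6
Reactants: 8 hexa-O-benzyl-8-[(2-allyloxy-4-benzyloxyphenyl)hydroxymethyl]epigallocatechin
Product: 9 hexa-O-benzyl-8-[(4-benzyloxy-2-hydroxyphenyl)hydroxymethyl]epigallocatechin (both carbinol epimers)
Conditions: Pd(PPh3)4 (5 mol %), morpholine, THF, rt; chromatography on Et3N-deactivated silica
Reagents that add atoms: none
Why: Tsuji–Trost-type deallylation, in which zerovalent palladium ionises the aryl allyl ether to a π-allyl complex and the phenoxide and morpholine captures the allyl group, runs in a neutral to basic medium that should leave the acid-labile diaryl carbinol and all benzyl ethers intact.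

Step 7
Reactants: 10 4-benzyloxybenzaldehyde
Product: 11 4-benzyloxystyrene
Conditions: Ph3PCH3Br, KOtBu, THF, 0 °C to rt
Reagents that add atoms: methyltriphenylphosphonium bromide, C[P+](c1ccccc1)(c1ccccc1)c1ccccc1.[Br-]
Why: Wittig methylenation of a non-enolisable aromatic aldehyde with the unstabilised ylide is a standard route to styrenes and the benzyl ether is inert to it.

Step 8
Reactants: 9 hexa-O-benzyl-8-[(4-benzyloxy-2-hydroxyphenyl)hydroxymethyl]epigallocatechin; 11 4-benzyloxystyrene
Product: 13 (2S,4S)-configured octa-O-benzyl ether of the target, via ortho-quinone methide 12 (not isolated)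
Conditions: 3,3'-bis(2,4,6-triisopropylphenyl)-1,1'-binaphthyl-2,2'-diyl N-triflylphosphoramide (10 mol %, the enantiomer that delivers 4S), 11 (3 equiv), CH2Cl2 (0.02 M), -40 °C to -10 °C
Reagents that add atoms: none
Why: The strong chiral acid protonates the doubly benzylic hydroxyl of 9, water leaves, and the (E)-ortho-quinone methide 12 (C8a=O, C4a=C4, ring D on C4) is held as a hydrogen-bonded ion pair by the phosphoramide anion; ring D carries only ethers, so ring A alone can become a neutral quinone methide. The CH2 terminus of the styrene attacks C4 while the quinone oxygen closes on the developing 4-benzyloxybenzyl cation at C2, a concerted but asynchronous inverse-demand hetero-Diels–Alder reaction of the known acid-catalysed ortho-quinone methide plus styrene type that leads to 2,4-diarylchromans. Ring C is closed in the [4+2] mode from the four-atom unit O1=C8a–C4a=C4 and the two styrene carbons (new bonds C3–C4 and O1–C2); in the stepwise limit O1 captures the C2 cation to give the same six-membered ring. C4 (S) is controlled by the catalyst, whose 3,3'-aryl groups block one face of the methide carbon and should override the weak bias of the remote ring F stereocentres, and C2 (S) is controlled by C4 through the endo transition state in which ring B lies under the diene of the (E)-methide, so that rings B and D end up cis, the diequatorial and more stable arrangement. The step needs regioselectivity (O1 to the benzylic carbon), secured by the polarisation of the electron-rich styrene, and chemoselectivity over self-alkylation at the free C6–H of ring D and over cationic oligomerisation of the styrene, secured by excess styrene, high dilution, low temperature and a low acid loading; a C4 epimer that may accompany the product is a diastereomer and should be separable by chromatography.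

Step 9
Reactants: 13 (2S,4S)-configured octa-O-benzyl ether of the target
Product: 14 target, (2R,3R)-8-[(2S,4S)-7-hydroxy-2-(4-hydroxyphenyl)chroman-4-yl]-2-(3,4,5-trihydroxyphenyl)chroman-3,5,7-triol
Conditions: H2 (1 atm), Pd(OH)2/C, THF/MeOH/H2O, rt
Reagents that add atoms: none
Why: Catalytic hydrogenolysis should cleave all eight O-benzyl ethers (seven aryl, one alkyl) to toluene under conditions in which benzylated oligomeric flavans are known to keep their ring C–O bonds and the C4–C8 link, and no stereocentre takes part.

**Compound list**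

1 | (-)-epigallocatechin, (2R,3R)-2-(3,4,5-trihydroxyphenyl)chroman-3,5,7-triol | Oc1cc(O)c2c(c1)O[C@H](c1cc(O)c(O)c(O)c1)[C@H](O)C2 | starting material
2 | (2R,3R)-5,7-bis(benzyloxy)-2-[3,4,5-tris(benzyloxy)phenyl]chroman-3-ol (5,7,3',4',5'-penta-O-benzylepigallocatechin) | c1ccccc1COc1cc(OCc3ccccc3)c2c(c1)O[C@H](c1cc(OCc3ccccc3)c(OCc3ccccc3)c(OCc3ccccc3)c1)[C@H](O)C2 | intermediate
3 | (2R,3R)-8-bromo-5,7-bis(benzyloxy)-2-[3,4,5-tris(benzyloxy)phenyl]chroman-3-ol | Brc1c(OCc3ccccc3)cc(OCc3ccccc3)c2c1O[C@H](c1cc(OCc3ccccc3)c(OCc3ccccc3)c(OCc3ccccc3)c1)[C@H](O)C2 | intermediate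
4 | (2R,3R)-8-bromo-3,5,7-tris(benzyloxy)-2-[3,4,5-tris(benzyloxy)phenyl]chroman (8-bromo-hexa-O-benzylepigallocatechin) | Brc1c(OCc3ccccc3)cc(OCc3ccccc3)c2c1O[C@H](c1cc(OCc3ccccc3)c(OCc3ccccc3)c(OCc3ccccc3)c1)[C@H](OCc1ccccc1)C2 | intermediate
5 | 4-benzyloxy-2-hydroxybenzaldehyde | O=Cc1ccc(OCc2ccccc2)cc1O | starting material
6 | 2-allyloxy-4-benzyloxybenzaldehyde | O=Cc1ccc(OCc2ccccc2)cc1OCC=C | intermediate
7 | 8-lithio-3,5,7,3',4',5'-hexa-O-benzylepigallocatechin (aryllithium) | [Li]c1c(OCc3ccccc3)cc(OCc3ccccc3)c2c1O[C@H](c1cc(OCc3ccccc3)c(OCc3ccccc3)c(OCc3ccccc3)c1)[C@H](OCc1ccccc1)C2 | intermediate (not isolated)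
8 | hexa-O-benzyl-8-[(2-allyloxy-4-benzyloxyphenyl)hydroxymethyl]epigallocatechin, both carbinol epimers (carbinol centre left undefined), ring F (2R,3R) | OC(c1ccc(OCc3ccccc3)cc1OCC=C)c1c(OCc3ccccc3)cc(OCc3ccccc3)c2c1O[C@H](c1cc(OCc3ccccc3)c(OCc3ccccc3)c(OCc3ccccc3)c1)[C@H](OCc1ccccc1)C2 | intermediate
9 | hexa-O-benzyl-8-[(4-benzyloxy-2-hydroxyphenyl)hydroxymethyl]epigallocatechin, both carbinol epimers (carbinol centre left undefined), ring F (2R,3R) | OC(c1ccc(OCc3ccccc3)cc1O)c1c(OCc3ccccc3)cc(OCc3ccccc3)c2c1O[C@H](c1cc(OCc3ccccc3)c(OCc3ccccc3)c(OCc3ccccc3)c1)[C@H](OCc1ccccc1)C2 | intermediate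
10 | 4-benzyloxybenzaldehyde | O=Cc1ccc(OCc2ccccc2)cc1 | starting material
11 | 4-benzyloxystyrene | C=Cc1ccc(OCc2ccccc2)cc1 | intermediate
12 | (E)-3-benzyloxy-6-[(hexa-O-benzylepigallocatechin-8-yl)methylidene]cyclohexa-2,4-dien-1-one (ring A ortho-quinone methide) | O=C1C=C(OCc3ccccc3)C=C/C1=C\c1c(OCc3ccccc3)cc(OCc3ccccc3)c2c1O[C@H](c1cc(OCc3ccccc3)c(OCc3ccccc3)c(OCc3ccccc3)c1)[C@H](OCc1ccccc1)C2 | intermediate (not isolated)
13 | (2S,4S)-7-benzyloxy-2-(4-benzyloxyphenyl)-4-[(2R,3R)-3,5,7-tris(benzyloxy)-2-(3,4,5-tris(benzyloxy)phenyl)chroman-8-yl]chroman (octa-O-benzyl target) | c6ccccc6COc1ccc([C@@H]2C[C@H](c3c(OCc6ccccc6)cc(OCc6ccccc6)c4c3O[C@H](c3cc(OCc6ccccc6)c(OCc6ccccc6)c(OCc6ccccc6)c3)[C@H](OCc6ccccc6)C4)c3ccc(OCc6ccccc6)cc3O2)cc1 | intermediate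
14 | (2R,3R)-8-[(2S,4S)-7-hydroxy-2-(4-hydroxyphenyl)chroman-4-yl]-2-(3,4,5-trihydroxyphenyl)chroman-3,5,7-triol | Oc1ccc([C@@H]2C[C@H](c3c(O)cc(O)c4c3O[C@H](c3cc(O)c(O)c(O)c3)[C@H](O)C4)c3ccc(O)cc3O2)cc1 | target

**Step count**

Total: 9 steps. Longest linear sequence: 7 steps (steps 1, 2, 3, 5, 6, 8, 9, from 1 to 14). Steps 4 and 7 are one-step side branches.

**Steps most likely to fail**

Risk 1, step 8. The catalyst may discriminate poorly between the faces of the methide carbon, because the twisted, di-ortho-substituted ring D crowds its pocket. The quinone methide may also be drained by self-alkylation at C6–H of ring D, and the styrene by cationic oligomerisation. The fallback sets out from 4 and comes back at 13; it buys the upper C2 centre and sets C4 relative to it.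
- Commercial (2S)-liquiritigenin is O-benzylated under Mitsunobu conditions (BnOH, PPh3, diisopropyl azodicarboxylate, THF), which avoid the basic medium in which flavanones racemise by ring opening. This should give (2S)-7,4'-di-O-benzylliquiritigenin F1.
- Bromide 4 is converted into aryllithium 7 as in step 5 and added to the ketone of F1 at -78 °C, giving the tertiary 4-aryl-flavan-4-ol F2 (either C4 epimer).
- Ionic hydrogenation of F2 (Et3SiH, CF3CO2H, CH2Cl2, -40 °C) goes through the C4 cation stabilised by the 7-benzyloxy group. Hydride should arrive along the axial trajectory of the half-chair that keeps ring B equatorial, giving the 2,4-cis compound 13, which is also the more stable epimer. The route continues with step 9.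

Risk 2, step 5. The bromine–lithium exchange may be incomplete, the hindered aryllithium may be protonated before it meets the aldehyde, or t-BuLi may attack benzylic C–H bonds. The fallback sets out from 2 and comes back at 9; it reverses the polarity and needs no organolithium.
- The 3-OH of 2 is benzylated (NaH, BnBr, THF) to hexa-O-benzylepigallocatechin F3.
- Vilsmeier–Haack formylation (POCl3, DMF, 0 °C to rt) should attack C8 of ring D for the same reasons as the bromination. It gives the C8 iminium chloride F4, which aqueous NaOAc hydrolyses to 8-formyl-hexa-O-benzylepigallocatechin F5; a minor C6 isomer would be removed by chromatography.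
- Bromomagnesium 3-benzyloxyphenoxide (from 3-benzyloxyphenol and EtMgBr, toluene/CH2Cl2, rt) is then hydroxyalkylated by F5 in the known ortho-specific manner. Magnesium holds the phenoxide oxygen and the aldehyde together and directs attack to the less hindered ortho carbon, para to the benzyloxy group, giving 9 directly. Steps 2 to 6 are bypassed.

Risk 3, step 9. The hydrogenolysis may stall at the last benzyl ethers as the polyphenol binds to the catalyst, the benzylic C2–O1 bonds may be opened reductively, or the pyrogallol ring may oxidise in air during handling. The fallback sets out from 13 and comes back at 14; it replaces hydrogenolysis by Lewis-acid dealkylation.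
- BCl3 with pentamethylbenzene as a non-basic benzyl-cation scavenger (CH2Cl2, -78 °C, then MeOH) should cleave the eight benzyl ethers.
- The low temperature is chosen to protect the acid-sensitive C4–C8 link, and the scavenger prevents C-benzylation of the electron-rich rings. No new compound arises on the way.

**Further compounds**

F1 | step 8 | (2S)-7-benzyloxy-2-(4-benzyloxyphenyl)chroman-4-one [(2S)-7,4'-di-O-benzylliquiritigenin] | c6ccccc6COc1ccc([C@@H]2CC(=O)c3ccc(OCc6ccccc6)cc3O2)cc1
F2 | step 8 | (2S)-7-benzyloxy-2-(4-benzyloxyphenyl)-4-(hexa-O-benzylepigallocatechin-8-yl)chroman-4-ol, either C4 epimer | c6ccccc6COc1ccc([C@@H]2CC(O)(c3c(OCc6ccccc6)cc(OCc6ccccc6)c4c3O[C@H](c3cc(OCc6ccccc6)c(OCc6ccccc6)c(OCc6ccccc6)c3)[C@H](OCc6ccccc6)C4)c3ccc(OCc6ccccc6)cc3O2)cc1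
F3 | step 5 | (2R,3R)-3,5,7-tris(benzyloxy)-2-[3,4,5-tris(benzyloxy)phenyl]chroman (hexa-O-benzylepigallocatechin) | c1ccccc1COc1cc(OCc3ccccc3)c2c(c1)O[C@H](c1cc(OCc3ccccc3)c(OCc3ccccc3)c(OCc3ccccc3)c1)[C@H](OCc1ccccc1)C2
F4 | step 5 | N,N-dimethyl-(hexa-O-benzylepigallocatechin-8-yl)methaniminium chloride | C[N+](C)=Cc1c(OCc3ccccc3)cc(OCc3ccccc3)c2c1O[C@H](c1cc(OCc3ccccc3)c(OCc3ccccc3)c(OCc3ccccc3)c1)[C@H](OCc1ccccc1)C2.[Cl-]
F5 | step 5 | 8-formyl-hexa-O-benzylepigallocatechin | O=Cc1c(OCc3ccccc3)cc(OCc3ccccc3)c2c1O[C@H](c1cc(OCc3ccccc3)c(OCc3ccccc3)c(OCc3ccccc3)c1)[C@H](OCc1ccccc1)C2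
F0 | step 9 | none | none
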